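The route rests on disconnecting the bond between carbinol carbon C25 and ring-fusion methine C13 (carbons counted along the target SMILES), the bond shared by cyclooctene ring B and cyclohexane ring C. The homoallylic array HO–C25–C13–C11(CH3) is read as the retron of a carbonyl–ene reaction. Dienone 26 already holds all skeletal carbons, with a prenyl arm on cyclopentane ring D and ring A as a cyclopentylidene ketone, and cyclises under Me2AlCl. One operation closes ring C, creates the tertiary alcohol, sets C13 and C25 and unveils the isopropenyl group that ring-closing metathesis then uses for ring B; hydroxyl-directed hydrogenation finally sets C11.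

Key step: step 17

Remark on labels: C1 vinylic methyl; C2=C3 tetrasubstituted alkene; C4, C5; C6 (methyl C7); C8; C9, C10; C11 (methyl C12); C13; C14; C15 (methyl C16); C17, C18; C19 (isopropyl C20–C22); C23; C24; C25 carbinol. Ring A: C3, C4, C5, C6, C8. Ring B: C2, C3, C8, C9, C10, C11, C13, C25. Ring C: C13, C14, C15, C23, C24, C25. Ring D: C15, C17, C18, C19, C23.

Assumption: (R)-β-citronellene and (S)-limonene are bought in high enantiomeric purity; they are the only sources of absolute configuration (C6 and C19).

**Fragment with ring A (steps 1–6)**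

Step 1
Reactants: 1 (R)-β-citronellene
Product: 3 (R)-4-methylhex-5-enal, via ozonide 2 (not isolated)
Conditions: O3 (1 equiv, Sudan Red 7B end point), CH2Cl2, −78 °C; then Me2S, −78 °C → rt
Reagents that add atoms: ozone, [O-][O+]=O
Why: Chemoselective ozonolysis, in which the electron-rich trisubstituted alkene is cleaved faster than the vinyl group when ozone is dosed to the indicator end point, and the C6 stereocentre is not touched.

Step 2
Reactants: 3 (R)-4-methylhex-5-enal
Product: 4 (R)-7,7-dibromo-3-methylhepta-1,6-diene
Conditions: CBr4, PPh3, CH2Cl2, 0 °C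
Reagents that add atoms: carbon tetrabromide, BrC(Br)(Br)Br
Why: Corey–Fuchs dibromo-olefination (Wittig-type reaction) of an unhindered aldehyde.

Step 3
Reactants: 4 (R)-7,7-dibromo-3-methylhepta-1,6-diene
Product: 6 (R)-3-methyloct-1-en-6-yne, via lithium acetylide 5 (not isolated)
Conditions: n-BuLi (2.1 equiv), THF, −78 °C; then CH3I, −78 °C → rt
Reagents that add atoms: iodomethane, CI
Why: Second stage of the Corey–Fuchs alkyne synthesis (bromine–lithium exchange and Fritsch–Buttenberg–Wiechell rearrangement), the acetylide then being methylated by SN2.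

Step 4
Reactants: 6 (R)-3-methyloct-1-en-6-yne
Product: 8 (1Z,2S,3R)-1-(1-iodoethylidene)-2-(iodomethyl)-3-methylcyclopentane, via zirconacycle 7 (not isolated)
Conditions: Cp2ZrCl2, n-BuLi (2 equiv), THF, −78 °C; add 6, → rt; then I2 (2.5 equiv), −78 °C → rt
Reagents that add atoms: iodine, II
Why: Zirconocene-mediated reductive enyne bicyclisation forms C3–C8 with zirconium on C2 cis to the new bond, so iodinolysis with retention should give the Z alkenyl iodide (iodine cis to C8), and C8 should be set trans to the C6 methyl group because that arrangement minimises strain in the bicyclic zirconacycle.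

Step 5
Reactants: 8 (1Z,2S,3R)-1-(1-iodoethylidene)-2-(iodomethyl)-3-methylcyclopentane
Product: 9 (1Z,2S,3R)-2-allyl-1-(1-iodoethylidene)-3-methylcyclopentane
Conditions: CH2=CHMgBr (3 equiv), CuI (10 mol%), THF, −40 → 0 °C
Reagents that add atoms: vinylmagnesium bromide, C=C[Mg]Br
Why: Copper-catalysed Kochi-type sp3–sp2 coupling of a Grignard reagent, which should take place at the primary alkyl iodide while the hindered tetrasubstituted alkenyl iodide stays inert at low temperature.

Step 6
Reactants: 9 (1Z,2S,3R)-2-allyl-1-(1-iodoethylidene)-3-methylcyclopentane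
Product: 11 (2Z)-2-[(2S,3R)-2-allyl-3-methylcyclopentylidene]-N-methoxy-N-methylpropanamide, via alkenyllithium 10 (not isolated)
Conditions: t-BuLi (2.1 equiv), Et2O, −78 °C; then ClC(O)N(OMe)Me, −78 → 0 °C
Reagents that add atoms: N-methoxy-N-methylcarbamoyl chloride, CON(C)C(Cl)=O
Why: Iodine–lithium exchange with retention of alkene geometry, followed by acylation of the alkenyllithium with a carbamoyl chloride, gives the Weinreb amide with the carbonyl group cis to C8.

**Fragment with ring D (steps 7–15)**

Step 7
Reactants: 12 (S)-limonene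
Product: 13 (S)-p-menth-1-ene
Conditions: H2 (1 atm), RhCl(PPh3)3 (2 mol%), toluene, rt
Reagents that add atoms: none
Why: Homogeneous hydrogenation with Wilkinson's catalyst reduces the 1,1-disubstituted isopropenyl alkene and leaves the trisubstituted ring alkene and the stereocentre untouched.

Step 8
Reactants: 13 (S)-p-menth-1-ene
Product: 15 (S)-3-isopropyl-6-oxoheptanal, via ozonide 14 (not isolated)
Conditions: O3, CH2Cl2, −78 °C; then Me2S, −78 °C → rt
Reagents that add atoms: ozone, [O-][O+]=O
Why: Ozonolysis with reductive work-up cleaves the ring alkene to the keto aldehyde.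

Step 9
Reactants: 15 (S)-3-isopropyl-6-oxoheptanal
Product: 16 (R)-5-isopropyl-2-methylcyclopent-1-ene-1-carbaldehyde
Conditions: piperidine (0.2 equiv), AcOH (0.2 equiv), toluene, 80 °C
Reagents that add atoms: none
Why: Amine-catalysed intramolecular aldol condensation, in which the aldehyde α-carbon closes the five-membered ring on the methyl ketone and dehydration gives the conjugated enal.

Step 10
Reactants: 16 (R)-5-isopropyl-2-methylcyclopent-1-ene-1-carbaldehyde
Product: 17 [(R)-5-isopropyl-2-methylcyclopent-1-en-1-yl]methanol
Conditions: NaBH4, CeCl3·7H2O, MeOH, 0 °C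
Reagents that add atoms: none
Why: Luche 1,2-reduction of the enal.

Step 11
Reactants: 17 [(R)-5-isopropyl-2-methylcyclopent-1-en-1-yl]methanol
Product: 19 ethyl 2-[(1R,3R)-3-isopropyl-1-methyl-2-methylenecyclopentyl]acetate, via ketene acetal 18 (not isolated)
Conditions: CH3C(OEt)3 (6 equiv), EtCO2H (0.1 equiv), 140 °C, EtOH distilled off
Reagents that add atoms: triethyl orthoacetate, CC(OCC)(OCC)OCC
Why: Johnson–Claisen rearrangement, whose [3,3] shift should form the quaternary centre C15 on the ring face opposite the neighbouring C19 isopropyl group, placing C14 trans to isopropyl.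

Step 12
Reactants: 19 ethyl 2-[(1R,3R)-3-isopropyl-1-methyl-2-methylenecyclopentyl]acetate
Product: 20 2-[(1R,3R)-3-isopropyl-1-methyl-2-methylenecyclopentyl]acetaldehyde
Conditions: i-Bu2AlH (1.05 equiv), CH2Cl2, −78 °C; aq. Rochelle salt, 0 °C
Reagents that add atoms: none
Why: Partial reduction of an ester to the aldehyde with one equivalent of i-Bu2AlH at low temperature, with no epimerisable centre next to the side chain.

Step 13
Reactants: 20 2-[(1R,3R)-3-isopropyl-1-methyl-2-methylenecyclopentyl]acetaldehyde
Product: 21 (1R,3R)-3-isopropyl-1-methyl-2-methylene-1-(3-methylbut-2-en-1-yl)cyclopentane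
Conditions: i-PrPPh3 iodide, n-BuLi, THF, 0 °C; then 20, −78 °C → rt
Reagents that add atoms: isopropyltriphenylphosphonium iodide, CC(C)[P+](c1ccccc1)(c1ccccc1)c1ccccc1.[I-]
Why: Wittig olefination with a non-stabilised disubstituted ylide, which installs the prenyl alkene C13=C11 without any geometry issue.

Step 14
Reactants: 21 (1R,3R)-3-isopropyl-1-methyl-2-methylene-1-(3-methylbut-2-en-1-yl)cyclopentane
Product: 23 [(1S,2R,5R)-5-isopropyl-2-methyl-2-(3-methylbut-2-en-1-yl)cyclopentyl]methanol, via alkylborane 22 (not isolated)
Conditions: 9-BBN (1.05 equiv), THF, 0 °C → rt; then NaOH, H2O2, 0 °C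
Reagents that add atoms: hydrogen peroxide, OO
Why: Hydroboration–oxidation, in which 9-BBN should react with the exocyclic 1,1-disubstituted alkene much faster than with the trisubstituted prenyl alkene and deliver hydrogen to C23 from the face of C14, away from the C15 methyl and C19 isopropyl groups, so that C24 becomes trans to C14.

Step 15
Reactants: 23 [(1S,2R,5R)-5-isopropyl-2-methyl-2-(3-methylbut-2-en-1-yl)cyclopentyl]methanol
Product: 24 (1R,2S,3R)-2-(iodomethyl)-3-isopropyl-1-methyl-1-(3-methylbut-2-en-1-yl)cyclopentane
Conditions: I2, PPh3, imidazole, CH2Cl2, 0 °C → rt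
Reagents that add atoms: iodine, II
Why: Appel-type iodination of the primary alcohol by SN2, to which the alkenes are inert.

**Union and endgame (steps 16–19)**

Step 16
Reactants: 24 (1R,2S,3R)-2-(iodomethyl)-3-isopropyl-1-methyl-1-(3-methylbut-2-en-1-yl)cyclopentane; 11 (2Z)-2-[(2S,3R)-2-allyl-3-methylcyclopentylidene]-N-methoxy-N-methylpropanamide
Product: 26 (3Z)-3-[(2S,3R)-2-allyl-3-methylcyclopentylidene]-1-[(1S,2R,5R)-5-isopropyl-2-methyl-2-(3-methylbut-2-en-1-yl)cyclopentyl]butan-2-one, via alkyllithium 25 (not isolated)
Conditions: 24, t-BuLi (2.1 equiv), Et2O/pentane, −78 °C; then 11, −78 → 0 °C; aq. NH4Cl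
Reagents that add atoms: none
Why: Weinreb ketone synthesis, in which the primary alkyllithium from iodine–lithium exchange attacks only the carbonyl group of the β,β-disubstituted unsaturated amide and the reaction stops at the ketone.

Step 17
Reactants: 26 (3Z)-3-[(2S,3R)-2-allyl-3-methylcyclopentylidene]-1-[(1S,2R,5R)-5-isopropyl-2-methyl-2-(3-methylbut-2-en-1-yl)cyclopentyl]butan-2-one
Product: 27 tricyclic tertiary alcohol: trans-fused ring C/D (octahydroindene) with an axial hydroxyl and the equatorial (Z)-1-[(2S,3R)-2-allyl-3-methylcyclopentylidene]ethyl group on C25 and an equatorial isopropenyl group on C13, cis to the hydroxyl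
Conditions: Me2AlCl (1.5 equiv), CH2Cl2, −78 → −20 °C; aq. Rochelle salt
Reagents that add atoms: none
Why: Type 1 intramolecular carbonyl–ene reaction, the ketone counterpart of the citronellal-to-isopulegol cyclisation: C13 of the prenyl alkene attacks the Me2AlCl-activated C25 carbonyl while an allylic hydrogen of a C11 methyl group passes to oxygen through a six-membered array, so that the C13–C25 bond, the tertiary alkoxide and the C11 isopropenyl group arise in one event. Ring C (C13, C14, C15, C23, C24, C25) closes in the 6-exo-trig mode at the carbonyl carbon through a chair in which the trans-fused ring D occupies two equatorial positions and the C15 methyl group is axial. C13 is controlled by this axial methyl group: the dimethylvinyl terminus avoids the 1,3-diaxial contact with it and stays equatorial, which gives the trans B/C ring-fusion hydrogen. C25 is controlled by the size of its two substituents: the branched 1-(cyclopentylidene)ethyl group should take the equatorial position and oxygen the axial one, gauche to C11 as the hydrogen transfer requires, which is the cis hydroxyl/isopropenyl relationship of the target. The step needs 1,2- instead of 1,4-attack on the enone and attack by the prenyl instead of the allyl alkene; the first is secured because the β-carbon C3 is fully substituted and would close an eight-membered ring, the second by the much higher nucleophilicity of the trisubstituted alkene. Me2AlCl also scavenges the proton (loss of methane), so the tertiary allylic alkoxide should not ionise.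

Step 18
Reactants: 27 tricyclic tertiary alcohol
Product: 28 10,11-didehydro derivative of the target (ring B closed, Z trisubstituted C10=C11 alkene)
Conditions: second-generation Hoveyda–Grubbs catalyst (10 mol%), toluene (2 mM), 80 °C
Reagents that add atoms: none
Why: Ring-closing metathesis, in which the catalyst should load on the allyl group and close onto the isopropenyl group because the two arms are equatorial and gauche on neighbouring carbons of ring C, while the tetrasubstituted C2=C3 alkene takes no part.

Step 19
Reactants: 28 10,11-didehydro derivative of the target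
Product: 29 target
Conditions: [Rh(nbd)(dppb)]BF4 (10 mol%), H2 (50 bar), CH2Cl2, rt
Reagents that add atoms: none
Why: Hydroxyl-directed homogeneous hydrogenation, in which the C25 hydroxyl binds rhodium and hydrogen should reach C11 of the homoallylic trisubstituted alkene from the face syn to oxygen (C11 methyl anti to the hydroxyl, as in the target), while this catalyst does not reduce the tetrasubstituted C2=C3 alkene.

**Compound list**

1 | (R)-β-citronellene, (R)-3,7-dimethylocta-1,6-diene | C=C[C@H](C)CCC=C(C)C | starting material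
2 | ozonide of 1, 5,5-dimethyl-3-[(R)-3-methylpent-4-en-1-yl]-1,2,4-trioxolane | C=C[C@H](C)CCC1OOC(C)(C)O1 | intermediate
3 | (R)-4-methylhex-5-enal | C=C[C@H](C)CCC=O | intermediate
4 | (R)-7,7-dibromo-3-methylhepta-1,6-diene | C=C[C@H](C)CCC=C(Br)Br | intermediate
5 | [(R)-5-methylhept-6-en-1-yn-1-yl]lithium | C=C[C@H](C)CCC#C[Li] | intermediate
6 | (R)-3-methyloct-1-en-6-yne | C=C[C@H](C)CCC#CC | intermediate
7 | zirconabicycle (zirconocene bridging C2 and C9; cyclopentadienyl ligands drawn σ-bonded) | CC1=C2CC[C@@H](C)[C@@H]2C[Zr]1(C1C=CC=C1)C1C=CC=C1 | intermediate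
8 | (1Z,2S,3R)-1-(1-iodoethylidene)-2-(iodomethyl)-3-methylcyclopentane | C/C(I)=C1\CC[C@@H](C)[C@@H]1CI | intermediate
9 | (1Z,2S,3R)-2-allyl-1-(1-iodoethylidene)-3-methylcyclopentane | C/C(I)=C1\CC[C@@H](C)[C@@H]1CC=C | intermediate
10 | alkenyllithium from 9 (lithium in place of iodine, same geometry) | C/C([Li])=C1\CC[C@@H](C)[C@@H]1CC=C | intermediate
11 | (2Z)-2-[(2S,3R)-2-allyl-3-methylcyclopentylidene]-N-methoxy-N-methylpropanamide | C/C(C(=O)N(C)OC)=C1\CC[C@@H](C)[C@@H]1CC=C | intermediate
12 | (S)-limonene | CC1=CC[C@H](CC1)C(C)=C | starting material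
13 | (S)-p-menth-1-ene | CC1=CC[C@H](CC1)C(C)C | intermediate
14 | ozonide of 13 (bicyclic 1,2,4-trioxolane, mixture at the two acetal carbons) | CC12CC[C@H](C(C)C)CC(OO1)O2 | intermediate
15 | (S)-3-isopropyl-6-oxoheptanal | O=CC[C@H](CCC(C)=O)C(C)C | intermediate
16 | (R)-5-isopropyl-2-methylcyclopent-1-ene-1-carbaldehyde | O=CC1=C(C)CC[C@@H]1C(C)C | intermediate
17 | [(R)-5-isopropyl-2-methylcyclopent-1-en-1-yl]methanol | OCC1=C(C)CC[C@@H]1C(C)C | intermediate
18 | mixed ketene acetal of 17 (1-ethoxyvinyl ether) | C=C(OCC)OCC1=C(C)CC[C@@H]1C(C)C | intermediate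
19 | ethyl 2-[(1R,3R)-3-isopropyl-1-methyl-2-methylenecyclopentyl]acetate | CCOC(=O)C[C@@]1(C)CC[C@H](C(C)C)C1=C | intermediate
20 | 2-[(1R,3R)-3-isopropyl-1-methyl-2-methylenecyclopentyl]acetaldehyde | O=CC[C@@]1(C)CC[C@H](C(C)C)C1=C | intermediate
21 | (1R,3R)-3-isopropyl-1-methyl-2-methylene-1-(3-methylbut-2-en-1-yl)cyclopentane | CC(C)=CC[C@@]1(C)CC[C@H](C(C)C)C1=C | intermediate
22 | B-alkyl-9-borabicyclo[3.3.1]nonane from 21 (boron on C24) | CC(C)=CC[C@@]1(C)CC[C@H](C(C)C)[C@@H]1CB1C2CCCC1CCC2 | intermediate
23 | [(1S,2R,5R)-5-isopropyl-2-methyl-2-(3-methylbut-2-en-1-yl)cyclopentyl]methanol | CC(C)=CC[C@@]1(C)CC[C@H](C(C)C)[C@@H]1CO | intermediate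
24 | (1R,2S,3R)-2-(iodomethyl)-3-isopropyl-1-methyl-1-(3-methylbut-2-en-1-yl)cyclopentane | CC(C)=CC[C@@]1(C)CC[C@H](C(C)C)[C@@H]1CI | intermediate
25 | alkyllithium from 24 (lithium on C24) | CC(C)=CC[C@@]1(C)CC[C@H](C(C)C)[C@@H]1C[Li] | intermediate
26 | (3Z)-3-[(2S,3R)-2-allyl-3-methylcyclopentylidene]-1-[(1S,2R,5R)-5-isopropyl-2-methyl-2-(3-methylbut-2-en-1-yl)cyclopentyl]butan-2-one | CC(C)=CC[C@@]1(C)CC[C@H](C(C)C)[C@@H]1CC(=O)/C(C)=C2/CC[C@@H](C)[C@@H]2CC=C | intermediate
27 | tricyclic tertiary alcohol (rings A, C, D; axial C25 hydroxyl, equatorial C13 isopropenyl, allyl on C8) | C/C(=C1\CC[C@@H](C)[C@@H]1CC=C)[C@@]2(O)C[C@H]3[C@@H](C(C)C)CC[C@]3(C)C[C@@H]2C(C)=C | intermediate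
28 | 10,11-didehydro derivative of the target | C/C1=C2\CC[C@@H](C)[C@@H]2C/C=C(C)\[C@H]2C[C@@]3(C)CC[C@H](C(C)C)[C@@H]3C[C@]12O | intermediate
29 | target | C/C1=C2\CC[C@@H](C)[C@@H]2CC[C@H](C)[C@H]2C[C@@]3(C)CC[C@H](C(C)C)[C@@H]3C[C@]12O | target

**Step count and risks**

Total step count: 19. Longest linear sequence: 13 steps (steps 7 to 19, from (S)-limonene).

Steps most likely to fail:

1. Step 17 (carbonyl–ene closure of ring C). What may go wrong: attack on the other face of the carbonyl group (hydroxyl equatorial), loss of the C2=C3 geometry while the enone is bound to the Lewis acid, or cation–alkene follow-up reactions if the closure runs stepwise. Fallback: ring C is closed before ring A is attached. It sets out from iodide 24, whose alkyllithium 25 is formylated with DMF to give the homologated aldehyde F1. The same C13–C25 ene closure (Me2AlCl, CH2Cl2, −78 °C), now on an aldehyde as in the isopulegol synthesis, gives the bicyclic secondary alcohol F2, and Dess–Martin periodinane oxidises it to the 2-isopropenyl ketone F3, in which C13 can settle in the equatorial configuration. Alkenyllithium 10, made from 9 as in step 6 and treated with CeCl3 to suppress enolisation, then adds to F3 from the equatorial direction (axial hydroxyl), and the route is rejoined at 27.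

2. Step 18 (metathesis to the trisubstituted cyclooctene). What may go wrong: no closure onto the hindered 1,1-disubstituted alkene next to the quaternary carbinol, with dimerisation through the allyl group or alkene migration instead. Fallback: reductive carbonyl coupling in place of metathesis. It sets out from 27, which is silylated (Me3SiOTf, 2,6-lutidine) to the trimethylsilyl ether F4. OsO4 (cat.)/NaIO4 should cleave the two terminal alkenes but not the shielded tetrasubstituted one and give the keto aldehyde F5. McMurry coupling (TiCl3(DME)1.5, Zn–Cu couple, DME, reflux, slow addition) closes ring B to the cyclooctene silyl ether F6, Bu4NF removes the silyl group, and the route is rejoined at 28.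

3. Step 19 (directed hydrogenation). What may go wrong: reduction or migration of the wrong alkene, or hydrogen delivery that is not controlled by the hydroxyl group. Fallback: from 28 directly to 29 by hydrogen-atom-transfer hydrogenation (Mn(dpm)3 cat., PhSiH3, t-BuOOH, i-PrOH, rt). This is a stepwise radical reduction in which the tertiary C11 radical should be quenched under thermodynamic control (methyl anti to C25, away from the axial hydroxyl) and which is slow for the tetrasubstituted alkene. It forms no new compound.

Further compounds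
F1 | step 17 | 2-[(1S,2R,5R)-5-isopropyl-2-methyl-2-(3-methylbut-2-en-1-yl)cyclopentyl]acetaldehyde | CC(C)=CC[C@@]1(C)CC[C@H](C(C)C)[C@@H]1CC=O
F2 | step 17 | trans-fused 7a-methyl-6-isopropenyl-3-isopropyloctahydro-1H-inden-5-ol (equatorial hydroxyl on C25, equatorial isopropenyl on C13) | O[C@H]1C[C@H]2[C@@H](C(C)C)CC[C@]2(C)C[C@@H]1C(C)=C
F3 | step 17 | trans-fused 7a-methyl-6-isopropenyl-3-isopropyloctahydro-5H-inden-5-one | O=C1C[C@H]2[C@@H](C(C)C)CC[C@]2(C)C[C@@H]1C(C)=C
F4 | step 18 | trimethylsilyl ether of 27 | C/C(=C1\CC[C@@H](C)[C@@H]1CC=C)[C@@]2(O[Si](C)(C)C)C[C@H]3[C@@H](C(C)C)CC[C@]3(C)C[C@@H]2C(C)=C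
F5 | step 18 | keto aldehyde (C10 aldehyde, C11 methyl ketone, C25 silyl ether) | C/C(=C1\CC[C@@H](C)[C@@H]1CC=O)[C@@]2(O[Si](C)(C)C)C[C@H]3[C@@H](C(C)C)CC[C@]3(C)C[C@@H]2C(C)=O
F6 | step 18 | trimethylsilyl ether of 28 | C/C1=C2\CC[C@@H](C)[C@@H]2C/C=C(C)\[C@H]2C[C@@]3(C)CC[C@H](C(C)C)[C@@H]3C[C@]12O[Si](C)(C)C
F0 | step 19 | none | none
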